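I wanted to know how much of the substrate stood as product and crystals together at the end of this run, and how far above saturation the solution then was.

1. the product and crystals together standing at 2.5 h, as a percentage of the substrate charged
2. concentration of product in solution at 2.5 h, in percent of saturation

substrate 0.050 M; free catalyst 0.25 mM; time 2.5 h

- amounts and yields of product count crystals too
- given per volume of solution although it is solid: crystals
- run time (flask): 2.5 h

    substrate + free catalyst ⇌ catalyst intermediate A (K1 = 1600 L mol⁻¹, k1 = 0.290 L mol⁻¹ s⁻¹)
    catalyst intermediate A ⇌ catalyst intermediate B (K2 = 1.31, k2 = 0.419 s⁻¹)
    crystals ⇌ product, rate k3*(cs3 - [product]) while solid is left; crystals form when [product] > cs3 (cs3 = 3.0 mM, k3 = 0.00654 s⁻¹)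
    catalyst intermediate B → free catalyst + product (k4 = 0.652 s⁻¹)

I looked for the one concentration that set the order of the rate, and I found it in the free catalyst. In the first instants substrate captured each free catalyst once in 69.0 s, while a captured catalyst came back free after 5.09 s on average, the way back between the intermediates counted. That stay was shorter than the wait, so nearly all of the catalyst stood free, as the resting state. Catalyst intermediate A went forward at 0.419 s⁻¹ against 1.81 × 10⁻⁴ s⁻¹ back, so I took each capture as a turnover and carried one quantity through the run: the pseudo-first-order constant, the capture rate constant times the catalyst charged, 0.261 h⁻¹.

By that constant I reckoned the product to reach its solubility after about 0.237 h. In the middle of the run crystals took up the excess, and their relaxation time of 153 s was shorter than the run, so I set the excess over solubility equal to the making rate divided by the dissolution coefficient. At the end I reckoned 47.9 % for product and crystals, and a making rate of 6.80 mM h⁻¹ put the solution at 110 % of saturation.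

The forecast gave 46.1 % and 109.6 %, on the ground that “the catalyst stays mostly free and the substrate decays almost first-order”; its yield lay below mine, which had counted the whole catalyst charge as free.

The simulation gave 46.1 % and 110 %.

This flask was stopped by its clock, with 53.9 % of the substrate still standing: the length of the run was the main reason, for product and crystals together stood at 46.1 % after 2.5 h against 99.8 % in the same flask left until 25.0 h. With 0.261 h⁻¹ I reckoned the substrate's half-life at 2.66 h, and the run of 2.5 h ended short of it. In the neighbour flask charged with 1.5 × 10⁻⁴ M of free catalyst, the constant fell to 0.157 h⁻¹, which I reckoned to give 32.4 % at the same time, and that flask stood at 30.8 %.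

(The rate constants were chosen freely, and the outcome is calculated.)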